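**Retrosynthetic overview**
1. Target 15 ⇐ 14 by reductive removal of a phenylsulfonyl group from the first side-chain carbon; the acetate is already in place.
2. 14 ⇐ 4 + 11: the bond between the ring CH2 and the allylic CH2 of the chain is made from the α-sulfonyl carbanion of the ring fragment and a C20 allylic bromide. Both carbons are natively electrophilic positions, and the sulfone reverses the polarity of the ring CH2.
3. 4 ⇐ 3 ⇐ 2 ⇐ 1: the only ring (ring A) is closed first, at the C10 stage, by cationic cyclization of (S)-6,7-epoxygeranyl phenyl sulfone; one asymmetric epoxidation sets both stereocentres.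
4. 11 ⇐ 10 ⇐ 9 ⇐ 5 + 6: the tail-to-tail C20 chain comes from γ-alkylation of the tiglic acid dienolate with farnesyl bromide.

Assumption: 13 and 14 are carried as the mixture of both epimers at the sulfonyl-bearing carbon (drawn without a descriptor there); step 8 erases this centre.

**Step 1**
Reactants: 1 geranyl bromide ((2E)-1-bromo-3,7-dimethylocta-2,6-diene)
Product: 2 geranyl phenyl sulfone ({[(2E)-3,7-dimethylocta-2,6-dien-1-yl]sulfonyl}benzene)
Conditions: PhSO2Na (1.2 equiv), DMF, rt
Reagents that add atoms: sodium benzenesulfinate (PhSO2Na), [Na+].[O-]S(=O)c1ccccc1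
Why: SN2 S-alkylation of the sulfinate at the primary allylic carbon gives the sulfone with the E-alkene unchanged; no stereocentre is formed.

**Step 2**
Reactants: 2 geranyl phenyl sulfone
Product: 3 (3S)-2,2-dimethyl-3-[(3E)-3-methyl-5-(phenylsulfonyl)pent-3-en-1-yl]oxirane ((S)-6,7-epoxygeranyl phenyl sulfone)
Conditions: L-fructose-derived Shi ketone (enantiomer of the usual D-fructose ketone, 0.3 equiv), Oxone (2KHSO5·KHSO4·K2SO4), K2CO3, Bu4NHSO4, MeCN–CH2(OMe)2–aq. Na2B4O7 buffer (pH 10.5), 0 °C
Reagents that add atoms: potassium peroxymonosulfate (KHSO5, the oxidant in Oxone), [K+].[O-]S(=O)(=O)OO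
Why: Shi asymmetric epoxidation: the chiral dioxirane reacts only at the electron-rich 6,7-alkene (the 2,3-alkene is deactivated by the allylic sulfone) through the spiro transition state, and the L-configured ketone delivers oxygen to the face that gives the (S)-epoxide (about 90–94% ee expected, to be raised by recrystallising 4).

**Step 3**
Reactants: 3 (S)-6,7-epoxygeranyl phenyl sulfone
Product: 4 (1S,5R)-4,6,6-trimethyl-5-[(phenylsulfonyl)methyl]cyclohex-3-en-1-ol
Conditions: ZrCl4 (1.2 equiv), CH2Cl2, −78 °C → rt; H2O quench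
Reagents that add atoms: none
Why: Lewis-acid epoxy-olefin (biomimetic cation–olefin) cyclization: the alkene attacks the tertiary epoxide carbon anti to the breaking C–O bond through a chair transition state, so the (S)-C–O centre is kept, the E-alkene places CH2SO2Ph equatorial and cis to the hydroxyl (5R), and proton loss from the ring CH2 gives mainly the endocyclic alkene (the minor exocyclic isomer is removed on AgNO3-impregnated silica); with a single alkene in the substrate no second ring can form.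

**Step 4**
Reactants: 5 tiglic acid ((2E)-2-methylbut-2-enoic acid); 6 (2E,6E)-farnesyl bromide ((2E,6E)-1-bromo-3,7,11-trimethyldodeca-2,6,10-triene)
Product: 9 (2E,6E,10E)-2,7,11,15-tetramethylhexadeca-2,6,10,14-tetraenoic acid, via dilithium dienolate of tiglic acid 7 (not isolated), via dicopper dienolate of tiglic acid 8 (not isolated)
Conditions: LiN(i-Pr)2 (2.2 equiv), THF, 0 °C; CuI (2.2 equiv), −78 °C; 6, −78 °C → rt; dilute aq. HCl work-up
Reagents that add atoms: none
Why: γ-Alkylation of a copper dienolate (vinylogous enolate alkylation): the copper dienolate attacks the primary allylic bromide through its terminal carbon in an SN2 sense, which builds the tail-to-tail C20 chain in one step and regenerates the conjugated acid as the more stable 2E isomer, while the 6E and 10E alkenes of 6 are untouched and no stereocentre is formed.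

**Step 5**
Reactants: 9 (2E,6E,10E)-2,7,11,15-tetramethylhexadeca-2,6,10,14-tetraenoic acid
Product: 10 (2E,6E,10E)-2,7,11,15-tetramethylhexadeca-2,6,10,14-tetraen-1-ol
Conditions: LiAlH4 (1.5 equiv), Et2O, 0 °C → rt
Reagents that add atoms: none
Why: Hydride reduction of the carboxylic acid: LiAlH4 reduces the conjugated acid in 1,2-fashion to the allylic alcohol and leaves the α-methyl trisubstituted alkene and its E geometry intact.

**Step 6**
Reactants: 10 (2E,6E,10E)-2,7,11,15-tetramethylhexadeca-2,6,10,14-tetraen-1-ol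
Product: 11 (2E,6E,10E)-1-bromo-2,7,11,15-tetramethylhexadeca-2,6,10,14-tetraene
Conditions: PBr3 (0.4 equiv), Et2O, −10 °C
Reagents that add atoms: phosphorus tribromide, BrP(Br)Br
Why: Conversion of a primary allylic alcohol to the bromide through its phosphite ester (SN2 by bromide) at low temperature keeps the position and E geometry of the alkene; 11 is used crude.

**Step 7 (key step)**
Reactants: 4 (1S,5R)-4,6,6-trimethyl-5-[(phenylsulfonyl)methyl]cyclohex-3-en-1-ol; 11 (2E,6E,10E)-1-bromo-2,7,11,15-tetramethylhexadeca-2,6,10,14-tetraene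
Product: 14 (1S,5R)-4,6,6-trimethyl-5-[(3E,7E,11E)-3,8,12,16-tetramethyl-1-(phenylsulfonyl)heptadeca-3,7,11,15-tetraen-1-yl]cyclohex-3-en-1-yl acetate, via dilithio dianion of the hydroxy sulfone 12 (not isolated), via lithium alkoxide of the coupled sulfone 13 (not isolated)
Conditions: n-BuLi (2.1 equiv), THF–DMPU, −78 → −30 °C; 11 (1.1 equiv), −78 → −20 °C; then Ac2O (3 equiv), DMAP (cat.), 0 °C → rt
Reagents that add atoms: acetic anhydride, CC(=O)OC(C)=O
Why: Alkylation of an α-sulfonyl carbanion: the sulfone makes the ring CH2 (natively an electrophilic C–X position, like the allylic CH2 of 11) nucleophilic, the soft allylic bromide reacts by SN2 at the carbanion and not at the hindered alkoxide of the unprotected dianion, neither ring stereocentre is touched, and the lithium alkoxide is O-acetylated in the same flask; the new sulfonyl-bearing centre forms as a mixture that step 8 erases.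

**Step 8**
Reactants: 14 (1S,5R)-4,6,6-trimethyl-5-[(3E,7E,11E)-3,8,12,16-tetramethyl-1-(phenylsulfonyl)heptadeca-3,7,11,15-tetraen-1-yl]cyclohex-3-en-1-yl acetate
Product: 15 (1S,5R)-4,6,6-trimethyl-5-[(3E,7E,11E)-3,8,12,16-tetramethylheptadeca-3,7,11,15-tetraen-1-yl]cyclohex-3-en-1-yl acetate (target, CNP0313409.1)
Conditions: 6% sodium amalgam Na(Hg), Na2HPO4, MeOH–THF, −20 °C
Reagents that add atoms: none
Why: Reductive desulfonylation by electron transfer cleaves the C–SO2Ph bond of the secondary alkyl sulfone and methanol protonates the carbanion, while the Na2HPO4 buffer keeps methoxide low so that the hindered secondary acetate and the isolated trisubstituted alkenes survive; the two ring stereocentres are untouched.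

**Compound list**
1 | geranyl bromide, (2E)-1-bromo-3,7-dimethylocta-2,6-diene | CC(C)=CCC/C(C)=C/CBr | starting material
2 | geranyl phenyl sulfone, {[(2E)-3,7-dimethylocta-2,6-dien-1-yl]sulfonyl}benzene | CC(C)=CCC/C(C)=C/CS(=O)(=O)c1ccccc1 | intermediate
3 | (3S)-2,2-dimethyl-3-[(3E)-3-methyl-5-(phenylsulfonyl)pent-3-en-1-yl]oxirane | CC1(C)O[C@H]1CC/C(C)=C/CS(=O)(=O)c2ccccc2 | intermediate
4 | (1S,5R)-4,6,6-trimethyl-5-[(phenylsulfonyl)methyl]cyclohex-3-en-1-ol (OH and CH2SO2Ph cis) | O[C@H]1CC=C(C)[C@@H](CS(=O)(=O)c2ccccc2)C1(C)C | intermediate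
5 | tiglic acid, (2E)-2-methylbut-2-enoic acid | C/C=C(\C)C(=O)O | starting material
6 | (2E,6E)-farnesyl bromide, (2E,6E)-1-bromo-3,7,11-trimethyldodeca-2,6,10-triene | CC(C)=CCC/C(C)=C/CC/C(C)=C/CBr | starting material
7 | dilithium dienolate of tiglic acid | [Li+].[Li+].[O-]C([O-])=C(C)C=C | intermediate
8 | dicopper dienolate of tiglic acid | [Cu+].[Cu+].[O-]C([O-])=C(C)C=C | intermediate
9 | (2E,6E,10E)-2,7,11,15-tetramethylhexadeca-2,6,10,14-tetraenoic acid | OC(=O)/C(C)=C/CC/C=C(\C)CC/C=C(\C)CCC=C(C)C | intermediate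
10 | (2E,6E,10E)-2,7,11,15-tetramethylhexadeca-2,6,10,14-tetraen-1-ol | OC/C(C)=C/CC/C=C(\C)CC/C=C(\C)CCC=C(C)C | intermediate
11 | (2E,6E,10E)-1-bromo-2,7,11,15-tetramethylhexadeca-2,6,10,14-tetraene | BrC/C(C)=C/CC/C=C(\C)CC/C=C(\C)CCC=C(C)C | intermediate
12 | dilithio dianion of 4 (lithium alkoxide and α-sulfonyl carbanion) | [Li+].[Li+].[O-][C@H]1CC=C(C)[C@@H]([CH-]S(=O)(=O)c2ccccc2)C1(C)C | intermediate
13 | lithium alkoxide of the C-alkylated hydroxy sulfone (both epimers at the sulfonyl carbon) | [Li+].[O-][C@H]1CC=C(C)[C@@H](C(C/C(C)=C/CC/C=C(\C)CC/C=C(\C)CCC=C(C)C)S(=O)(=O)c2ccccc2)C1(C)C | intermediate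
14 | (1S,5R)-4,6,6-trimethyl-5-[(3E,7E,11E)-3,8,12,16-tetramethyl-1-(phenylsulfonyl)heptadeca-3,7,11,15-tetraen-1-yl]cyclohex-3-en-1-yl acetate (both epimers at the sulfonyl carbon) | CC(=O)O[C@H]1CC=C(C)[C@@H](C(C/C(C)=C/CC/C=C(\C)CC/C=C(\C)CCC=C(C)C)S(=O)(=O)c2ccccc2)C1(C)C | intermediate
15 | (1S,5R)-4,6,6-trimethyl-5-[(3E,7E,11E)-3,8,12,16-tetramethylheptadeca-3,7,11,15-tetraen-1-yl]cyclohex-3-en-1-yl acetate | CC(=O)O[C@H]1CC=C(C)[C@@H](CC/C(C)=C/CC/C=C(\C)CC/C=C(\C)CCC=C(C)C)C1(C)C | target

**Step count and risks**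
Total: 8 steps. Longest linear sequence: 5 steps (1 → 2 → 3 → 4 → 14 → 15, or 6 → 9 → 10 → 11 → 14 → 15).

The three steps most likely to fail:

- **Step 3** (endocyclic versus exocyclic proton loss, competing hydride shift to a ketone). Fallback, setting out from 3 and coming back at 4: the ring is closed by a radical route. Cp2TiCl2 (2.2 equiv) and Mn dust in THF generate trivalent titanium (Cp2TiCl), which opens the epoxide homolytically. 6-Endo radical cyclization and β-hydride loss from the titanium alkyl give the exocyclic isomer (1S,3R)-2,2-dimethyl-4-methylidene-3-[(phenylsulfonyl)methyl]cyclohexan-1-ol F1. RhCl3·3H2O (cat.) in EtOH at 70 °C then moves the double bond into the ring to give 4.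

- **Step 4** (γ- versus α-alkylation of the dienolate and the 2E/2Z ratio). Fallback, setting out from 6 and coming back at 10: alkylation of lithiated acetaldehyde N-tert-butylimine (LiN(i-Pr)2, THF, −78 °C) with 6 gives (4E,8E)-N-tert-butyl-5,9,13-trimethyltetradeca-4,8,12-trien-1-imine F2. Aqueous oxalic acid hydrolyses it to (4E,8E)-5,9,13-trimethyltetradeca-4,8,12-trienal F3. E-selective Wittig olefination with Ph3P=C(CH3)CO2Et in CH2Cl2 gives ethyl (2E,6E,10E)-2,7,11,15-tetramethylhexadeca-2,6,10,14-tetraenoate F4. i-Bu2AlH (CH2Cl2, −78 °C) reduces it to 10.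

- **Step 7** (hindered carbanion next to a quaternary carbon, O- versus C-alkylation of the dianion). Fallback, setting out from 3 and 11 and coming back at 14: the order of ring closure and coupling is swapped. The unhindered allylic sulfonyl carbanion of 3 (n-BuLi, THF, −78 °C) is alkylated with 11 to give (3S)-2,2-dimethyl-3-[(3E,7E,11E,15E)-3,7,12,16,20-pentamethyl-5-(phenylsulfonyl)henicosa-3,7,11,15,19-pentaen-1-yl]oxirane F5. ZrCl4 in CH2Cl2 then closes ring A to (1S,5R)-4,6,6-trimethyl-5-[(3E,7E,11E)-3,8,12,16-tetramethyl-1-(phenylsulfonyl)heptadeca-3,7,11,15-tetraen-1-yl]cyclohex-3-en-1-ol F6; here a second ring closure onto the next chain alkene can compete. Ac2O, pyridine and DMAP give 14.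

**Further compounds**
F1 | step 3 | (1S,3R)-2,2-dimethyl-4-methylidene-3-[(phenylsulfonyl)methyl]cyclohexan-1-ol | O[C@H]1CCC(=C)[C@@H](CS(=O)(=O)c2ccccc2)C1(C)C
F2 | step 4 | (4E,8E)-N-tert-butyl-5,9,13-trimethyltetradeca-4,8,12-trien-1-imine | CC(C)(C)N=CCC/C=C(\C)CC/C=C(\C)CCC=C(C)C
F3 | step 4 | (4E,8E)-5,9,13-trimethyltetradeca-4,8,12-trienal | O=CCC/C=C(\C)CC/C=C(\C)CCC=C(C)C
F4 | step 4 | ethyl (2E,6E,10E)-2,7,11,15-tetramethylhexadeca-2,6,10,14-tetraenoate | CCOC(=O)/C(C)=C/CC/C=C(\C)CC/C=C(\C)CCC=C(C)C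
F5 | step 7 | (3S)-2,2-dimethyl-3-[(3E,7E,11E,15E)-3,7,12,16,20-pentamethyl-5-(phenylsulfonyl)henicosa-3,7,11,15,19-pentaen-1-yl]oxirane (both epimers at the sulfonyl carbon) | CC1(C)O[C@H]1CC/C(C)=C/C(C/C(C)=C/CC/C=C(\C)CC/C=C(\C)CCC=C(C)C)S(=O)(=O)c2ccccc2
F6 | step 7 | (1S,5R)-4,6,6-trimethyl-5-[(3E,7E,11E)-3,8,12,16-tetramethyl-1-(phenylsulfonyl)heptadeca-3,7,11,15-tetraen-1-yl]cyclohex-3-en-1-ol (both epimers at the sulfonyl carbon) | O[C@H]1CC=C(C)[C@@H](C(C/C(C)=C/CC/C=C(\C)CC/C=C(\C)CCC=C(C)C)S(=O)(=O)c2ccccc2)C1(C)C
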